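Readings and results were computed on assumed constants; scatter was added.

Of a charge of 0.15 M substrate, the oak run holds 3.9% unreacted after 4.00 min and 0.5% after 30.0 min, while target and isomer of the product lie near 90.0% and 9.8% in the late readings.

| flask | substrate | remark | time |
|---|---|---|---|
| oak | 0.15 M | the very flask that is asked about, followed so far |  |
| flask | 0.15 M |  | 1.0 h |

oak run (percent of the substrate charged)

| time / min | substrate / % | target / % | isomer of the product / % |
|---|---|---|---|
| 4.00 | 3.9 | 87.1 | 9.5 |
| 8.00 | 2.0 | 88.0 | 10.0 |
| 12.0 | 1.2 | 88.7 | 10.1 |
| 15.0 | 1.0 | 88.8 | 10.2 |
| 20.0 | 1.0 | 89.8 | 9.8 |
| 25.0 | 0.6 | 90.0 | 9.8 |
| 30.0 | 0.5 | 89.6 | 10.2 |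

(readings scatter by 0.3 percentage points)

- percentages count the substrate that a species holds: one target or isomer of the product counts as two
- the numbers in the tables scatter by 0.3 percentage points (one standard deviation)
- the reaction counts as stopped when no species that holds the substrate changes by six tenths of a point or more over the second half of the time

1. the state of affairs at 1.0 h: stopped, and by what, or still going (forward and back rates have come level / all of the substrate has reacted / it is still moving)
2. how much of the substrate has reacted by 1.0 h
3. how much target there is at 1.0 h, in percent of the substrate charged
4. how much isomer of the product there is at 1.0 h, in percent of the substrate charged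

Two chemists read the tail of c(substrate) differently. The first works with the fraction left, f, which is c(substrate) over its charge. If two substrate join at each turn, the reciprocal of f climbs by one in each equal span of time. The oak reading at 8.00 min puts that span at 0.163 min. This charge half-life, the first half-life of a second-order decay, is the time for f to fall to half, and it gives f = τ/(τ+t).

From that early reading, f at 30.0 min comes to 0.540%, and the oak run reads 0.5% there. The flask is the oak run followed further, so at 1.0 h f is 0.271%. Over the second half of the time f falls 0.27 percentage points, which the stopping rule counts as stopped, with 0.271% of the substrate left.

The second chemist sees the readings at 15.0 min and 20.0 min level and the last two nearly so. She takes their mean, 0.550%, as a floor where forward and back rates have come level, with 99.5% reacted. At 1.0 h the two views part by 0.28 points, less than the scatter of 0.3 points. I side with the first, since an early reading lands on the late one without a floor.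

The forecast says all of the substrate has reacted, with 99.7% reacted, 89.8% target and 10% isomer, and of a plateau it says “nothing requires it, and the last points are still falling”.

    2 substrate → target (k = 0.350 /M/s)
    target ⇌ isomer of the product (K = 0.110, k = 0.0280 /s)

The flask gives all of the substrate has reacted, with 99.7% reacted, 89.9% target and 9.88% isomer. Its substrate stands at 0.26% beside the reckoned 0.271%, and at 0.0264% after 10.0 h, below the floor. From 0.500 h to 1.00 h its fall of 0.26 points is within the scatter, so single readings over that span do not part the two views. The joining of substrate into target has 99% of its turnover behind it by 0.200 h, and the passing of target into isomer ran alongside it, with a relaxation half-life of 0.0409 min, short against the time. The charge half-life scales inversely with the charge, so at 0.060 M it is 0.408 min, which gives f = 0.675%, and that neighbour flask holds 0.66%.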